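**Plan**
Cuts: (a) the E C=C between C6 of the benzodioxine and the outer resorcinol ring. (b) Together, the C3–aryl bond to the 3,4-dihydroxyphenyl ring and the O1–C2 bond. (c) The O4–C3 bond, leading back to a phenol and an arylacetylene.
Enabling feature: in the ring segment O1–C2–C3–O4, C3 carries O4 and C2 is benzylic to the 3,5-dihydroxyphenyl ring. Once cut (b) is made, C2=C3 is the alkene of a β-aryloxystyrene hanging from O4, with O1–H beside it on the benzo ring. The enol-ether and styrene polarisations both send an incoming aryl group to C3 and the metal to C2.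
Forward order: the alkyne is made from the resorcinol aldehyde, and the 3-OH of 4-O-allyl methyl protocatechuate adds to it anti (O4–C3, Z-alkene). Deallylation frees O1–H, and a one-pot arylation/etherification closes the only ring to be built, the 1,4-dioxane. Ester → aldehyde → stilbene and removal of six acetals complete the route.
Stereochemistry: 3R comes from ligand-controlled choice of the alkene face at migratory insertion. 2S is relayed from it, because syn carbopalladation and backside C–O closure on a Z-alkene can give only the cis pair. The E-stilbene comes from the phosphonate olefination.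

Key step: step 8

Assumption: the sense of induction of BINAP on this new substrate class cannot be predicted, so the ligand used is whichever antipode directs the aryl group to the Re face of the enol-ether carbon; enantiomeric purity is to be checked by chiral HPLC and, if needed, raised by crystallisation at the ester stage.

**Step 1**
Reactants: 1 3,5-dihydroxybenzaldehyde
Product: 2 3,5-bis(methoxymethoxy)benzaldehyde
Conditions: MOMCl (2.6 equiv), i-Pr2NEt (3 equiv), CH2Cl2, 0 °C → rt
Reagents that add atoms: chloromethyl methyl ether, COCCl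
Why: Williamson-type O-alkylation of both phenols with the reactive α-chloro ether under amine base is standard acetal protection and leaves the aldehyde untouched.

**Step 2**
Reactants: 2 3,5-bis(methoxymethoxy)benzaldehyde
Product: 3 1-ethynyl-3,5-bis(methoxymethoxy)benzene
Conditions: dimethyl (1-diazo-2-oxopropyl)phosphonate (1.2 equiv), K2CO3 (2 equiv), MeOH, rt
Reagents that add atoms: Ohira–Bestmann reagent, COP(=O)(OC)C(=[N+]=[N-])C(C)=O
Why: The Ohira–Bestmann variant of the Seyferth–Gilbert homologation turns non-enolisable aryl aldehydes into terminal alkynes under carbonate/methanol conditions that MOM ethers tolerate.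

**Step 3**
Reactants: 4 methyl 3,4-dihydroxybenzoate
Product: 5 methyl 3-hydroxy-4-(prop-2-enyloxy)benzoate
Conditions: allyl bromide (1.0 equiv), K2CO3 (1.0 equiv), DMF, 0 °C → rt
Reagents that add atoms: allyl bromide, C=CCBr
Why: Williamson etherification with one equivalent of weak base is selective because the 4-OH, conjugated with the para ester, is the more acidic phenol and is ionised first, a selectivity well established for protocatechuic esters and aldehydes.

**Step 4**
Reactants: 5 methyl 3-hydroxy-4-(prop-2-enyloxy)benzoate; 3 1-ethynyl-3,5-bis(methoxymethoxy)benzene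
Product: 6 methyl 3-{(Z)-2-[3,5-bis(methoxymethoxy)phenyl]ethenyloxy}-4-(prop-2-enyloxy)benzoate
Conditions: Cs2CO3 (30 mol %), dry DMSO, 90 °C, stopped at full conversion of 5
Reagents that add atoms: none
Why: Base-catalysed nucleophilic hydrophenoxylation of an arylacetylene in a dipolar aprotic solvent puts oxygen on the terminal carbon (benzylic carbanion) and runs by anti addition, so the kinetic product should be the Z-enol ether provided heating ends before Z-to-E equilibration.

**Step 5**
Reactants: 6 methyl 3-{(Z)-2-[3,5-bis(methoxymethoxy)phenyl]ethenyloxy}-4-(prop-2-enyloxy)benzoate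
Product: 7 methyl 3-{(Z)-2-[3,5-bis(methoxymethoxy)phenyl]ethenyloxy}-4-hydroxybenzoate
Conditions: Pd(PPh3)4 (5 mol %), morpholine (3 equiv), THF, rt; chromatography on Et3N-washed silica
Reagents that add atoms: none
Why: In this Tsuji–Trost deallylation zerovalent palladium ionises the allyl ether of the acidic para-ester phenol and morpholine traps the π-allyl unit under neutral conditions that spare the alkene geometry, the MOM acetals and the ester.

**Step 6**
Reactants: 8 4-bromobenzene-1,2-diol (4-bromocatechol)
Product: 9 4-bromo-1,2-bis(methoxymethoxy)benzene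
Conditions: MOMCl (2.6 equiv), i-Pr2NEt (3 equiv), CH2Cl2, 0 °C → rt, argon
Reagents that add atoms: chloromethyl methyl ether, COCCl
Why: The same Williamson-type acetal protection as in step 1, run under inert gas to avoid catechol oxidation, caps both phenols.

**Step 7**
Reactants: 9 4-bromo-1,2-bis(methoxymethoxy)benzene
Product: 10 4-iodo-1,2-bis(methoxymethoxy)benzene
Conditions: NaI (2 equiv), CuI (5 mol %), trans-N,N′-dimethylcyclohexane-1,2-diamine (10 mol %), dioxane, 110 °C
Reagents that add atoms: sodium iodide, [Na+].[I-]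
Why: The copper-catalysed aromatic Finkelstein exchange, driven by precipitation of NaBr, supplies the iodide needed for low-temperature oxidative addition and avoids organolithium chemistry next to the directing MOM groups.

**Step 8**
Reactants: 7 methyl 3-{(Z)-2-[3,5-bis(methoxymethoxy)phenyl]ethenyloxy}-4-hydroxybenzoate; 10 4-iodo-1,2-bis(methoxymethoxy)benzene
Product: 11 methyl (2S,3R)-3-[3,4-bis(methoxymethoxy)phenyl]-2-[3,5-bis(methoxymethoxy)phenyl]-2,3-dihydro-1,4-benzodioxine-6-carboxylate (cis)
Conditions: 10 (1.3 equiv), Pd2(dba)3·CHCl3 (2.5 mol %), BINAP (6 mol %, the enantiomer that gives the (2S,3R) product), Ag2CO3 (1.2 equiv), 4 Å MS, THF, 50 °C, dark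
Reagents that add atoms: none
Why: Proposed new method: oxidative addition of 10 to zerovalent palladium and removal of iodide by silver should give a cation of the type [Pd(Ar)(BINAP)]+ that binds the Z-alkene of 7 and inserts syn, the aryl group moving to the oxygen-bearing carbon (future C3) and the metal to the benzylic carbon (future C2), where it is held as an η3-benzyl unit over the resorcinol ring so that, with the chelating diphosphine, no cis site is left for β-hydride loss. The phenoxide para to the ester, a stabilised nucleophile set free by carbonate, then attacks C2 on the face away from palladium, which forms O1–C2, closes the 1,4-dioxane ring in a 6-exo-tet mode and returns zerovalent palladium. The closest known reaction types are the cationic asymmetric Mizoroki–Heck arylation of cyclic cis-enol ethers (aryl to the O-bearing carbon), Heck/Tsuji–Trost carboetherification of 1,3-dienes with phenols, and the invertive outer-sphere substitution of η3-benzylpalladium cations by phenols and amines, but their combination on an acyclic β-aryloxystyrene has not been shown. C3 is controlled by the ligand, which has to present the Re face of the OCH= carbon to the migrating aryl group (3R), whereas C2 is controlled by the mechanism and the alkene geometry, because syn carbopalladation plus inversion is an overall anti addition and on the Z-alkene this leads only to the cis (2S,3R) pair. The step needs regioselectivity, secured by the concordant enol-ether and styrene polarisation, face selectivity, secured by the ligand, and a ring closure that is faster than β-hydride elimination, β-aryloxide elimination or inner-sphere C–O bond formation with retention, secured by the ortho placement of the nucleophile on the same catechol unit and by the coordinatively saturated η3 complex.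

**Step 9**
Reactants: 11 methyl (2S,3R)-3-[3,4-bis(methoxymethoxy)phenyl]-2-[3,5-bis(methoxymethoxy)phenyl]-2,3-dihydro-1,4-benzodioxine-6-carboxylate
Product: 12 {(2S,3R)-3-[3,4-bis(methoxymethoxy)phenyl]-2-[3,5-bis(methoxymethoxy)phenyl]-2,3-dihydro-1,4-benzodioxin-6-yl}methanol
Conditions: i-Bu2AlH (3 equiv), CH2Cl2, −78 → 0 °C; aq. potassium sodium tartrate
Reagents that add atoms: none
Why: Hydride reduction of an aryl ester with excess i-Bu2AlH goes cleanly to the benzylic alcohol and touches neither the acetals nor the benzylic aryl ethers at C2 and C3.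

**Step 10**
Reactants: 12 {(2S,3R)-3-[3,4-bis(methoxymethoxy)phenyl]-2-[3,5-bis(methoxymethoxy)phenyl]-2,3-dihydro-1,4-benzodioxin-6-yl}methanol
Product: 13 (2S,3R)-3-[3,4-bis(methoxymethoxy)phenyl]-2-[3,5-bis(methoxymethoxy)phenyl]-2,3-dihydro-1,4-benzodioxine-6-carbaldehyde
Conditions: activated MnO2 (excess), CH2Cl2, rt
Reagents that add atoms: none
Why: Heterogeneous MnO2 oxidation is selective for benzylic alcohols, stops at the aldehyde and is neutral, so the two stereocentres are not at risk.

**Step 11**
Reactants: 2 3,5-bis(methoxymethoxy)benzaldehyde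
Product: 14 [3,5-bis(methoxymethoxy)phenyl]methanol
Conditions: NaBH4, MeOH, 0 °C
Reagents that add atoms: none
Why: Borohydride reduction of an aryl aldehyde is fast and leaves acetals unchanged.

**Step 12**
Reactants: 14 [3,5-bis(methoxymethoxy)phenyl]methanol
Product: 15 1-(bromomethyl)-3,5-bis(methoxymethoxy)benzene
Conditions: CBr4 (1.2 equiv), PPh3 (1.25 equiv), CH2Cl2, 0 °C
Reagents that add atoms: carbon tetrabromide, BrC(Br)(Br)Br
Why: The Appel reaction replaces the primary benzylic hydroxyl by SN2 attack of bromide on the oxyphosphonium ion under nearly neutral conditions that keep MOM ethers.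

**Step 13**
Reactants: 15 1-(bromomethyl)-3,5-bis(methoxymethoxy)benzene
Product: 16 diethyl [3,5-bis(methoxymethoxy)benzyl]phosphonate
Conditions: P(OEt)3 (neat, excess), 120 °C
Reagents that add atoms: triethyl phosphite, CCOP(OCC)OCC
Why: The Michaelis–Arbuzov reaction of a primary benzylic bromide is reliable, and volatile bromoethane leaves the melt.

**Step 14**
Reactants: 13 (2S,3R)-3-[3,4-bis(methoxymethoxy)phenyl]-2-[3,5-bis(methoxymethoxy)phenyl]-2,3-dihydro-1,4-benzodioxine-6-carbaldehyde; 16 diethyl [3,5-bis(methoxymethoxy)benzyl]phosphonate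
Product: 17 (2S,3R)-3-[3,4-bis(methoxymethoxy)phenyl]-2-[3,5-bis(methoxymethoxy)phenyl]-6-{(E)-2-[3,5-bis(methoxymethoxy)phenyl]ethenyl}-2,3-dihydro-1,4-benzodioxine
Conditions: 16 (1.2 equiv), KOt-Bu (1.2 equiv), THF, 0 °C, then 13, 0 °C → rt
Reagents that add atoms: none
Why: Horner–Wadsworth–Emmons olefination with a benzylic phosphonate anion gives the E-stilbene through reversible addition, and the base cannot open the dioxane ring because C2 and C3 bear no acidic hydrogen and the para-phenol that could form a quinone methide is still masked.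

**Step 15**
Reactants: 17 (2S,3R)-3-[3,4-bis(methoxymethoxy)phenyl]-2-[3,5-bis(methoxymethoxy)phenyl]-6-{(E)-2-[3,5-bis(methoxymethoxy)phenyl]ethenyl}-2,3-dihydro-1,4-benzodioxine
Product: 18 5-{(E)-2-[(2S,3R)-3-(3,4-dihydroxyphenyl)-2-(3,5-dihydroxyphenyl)-2,3-dihydro-1,4-benzodioxin-6-yl]ethenyl}benzene-1,3-diol (CNP0283264.2)
Conditions: HCl (about 0.5 M) in MeOH–THF, 0 → 15 °C, argon; pH 6 phosphate buffer
Reagents that add atoms: none
Why: In this acid-catalysed transacetalisation with methanol the MOM acetals protonate and cleave much faster than the benzylic aryl ethers at C2 and C3, whose ionisation is further slowed by the vicinal oxygen, so a short cold exposure with a slightly acidic quench should free the six phenols with the cis relationship and the E-alkene intact.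

**Compound list**
1 | 3,5-dihydroxybenzaldehyde | O=Cc1cc(O)cc(O)c1 | starting material
2 | 3,5-bis(methoxymethoxy)benzaldehyde | O=Cc1cc(OCOC)cc(OCOC)c1 | intermediate
3 | 1-ethynyl-3,5-bis(methoxymethoxy)benzene | C#Cc1cc(OCOC)cc(OCOC)c1 | intermediate
4 | methyl 3,4-dihydroxybenzoate | COC(=O)c1ccc(O)c(O)c1 | starting material
5 | methyl 3-hydroxy-4-(prop-2-enyloxy)benzoate | COC(=O)c1ccc(OCC=C)c(O)c1 | intermediate
6 | methyl 3-{(Z)-2-[3,5-bis(methoxymethoxy)phenyl]ethenyloxy}-4-(prop-2-enyloxy)benzoate | COC(=O)c1ccc(OCC=C)c(O/C=C\c2cc(OCOC)cc(OCOC)c2)c1 | intermediate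
7 | methyl 3-{(Z)-2-[3,5-bis(methoxymethoxy)phenyl]ethenyloxy}-4-hydroxybenzoate | COC(=O)c1ccc(O)c(O/C=C\c2cc(OCOC)cc(OCOC)c2)c1 | intermediate
8 | 4-bromobenzene-1,2-diol | Oc1ccc(Br)cc1O | starting material
9 | 4-bromo-1,2-bis(methoxymethoxy)benzene | COCOc1ccc(Br)cc1OCOC | intermediate
10 | 4-iodo-1,2-bis(methoxymethoxy)benzene | COCOc1ccc(I)cc1OCOC | intermediate
11 | methyl (2S,3R)-3-[3,4-bis(methoxymethoxy)phenyl]-2-[3,5-bis(methoxymethoxy)phenyl]-2,3-dihydro-1,4-benzodioxine-6-carboxylate | COC(=O)c1ccc2c(c1)O[C@H](c1ccc(OCOC)c(OCOC)c1)[C@H](c1cc(OCOC)cc(OCOC)c1)O2 | intermediate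
12 | {(2S,3R)-3-[3,4-bis(methoxymethoxy)phenyl]-2-[3,5-bis(methoxymethoxy)phenyl]-2,3-dihydro-1,4-benzodioxin-6-yl}methanol | OCc1ccc2c(c1)O[C@H](c1ccc(OCOC)c(OCOC)c1)[C@H](c1cc(OCOC)cc(OCOC)c1)O2 | intermediate
13 | (2S,3R)-3-[3,4-bis(methoxymethoxy)phenyl]-2-[3,5-bis(methoxymethoxy)phenyl]-2,3-dihydro-1,4-benzodioxine-6-carbaldehyde | O=Cc1ccc2c(c1)O[C@H](c1ccc(OCOC)c(OCOC)c1)[C@H](c1cc(OCOC)cc(OCOC)c1)O2 | intermediate
14 | [3,5-bis(methoxymethoxy)phenyl]methanol | OCc1cc(OCOC)cc(OCOC)c1 | intermediate
15 | 1-(bromomethyl)-3,5-bis(methoxymethoxy)benzene | BrCc1cc(OCOC)cc(OCOC)c1 | intermediate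
16 | diethyl [3,5-bis(methoxymethoxy)benzyl]phosphonate | CCOP(=O)(Cc1cc(OCOC)cc(OCOC)c1)OCC | intermediate
17 | (2S,3R)-3-[3,4-bis(methoxymethoxy)phenyl]-2-[3,5-bis(methoxymethoxy)phenyl]-6-{(E)-2-[3,5-bis(methoxymethoxy)phenyl]ethenyl}-2,3-dihydro-1,4-benzodioxine | COCOc1cc(OCOC)cc(/C=C/c2ccc3c(c2)O[C@H](c2ccc(OCOC)c(OCOC)c2)[C@H](c2cc(OCOC)cc(OCOC)c2)O3)c1 | intermediate
18 | 5-{(E)-2-[(2S,3R)-3-(3,4-dihydroxyphenyl)-2-(3,5-dihydroxyphenyl)-2,3-dihydro-1,4-benzodioxin-6-yl]ethenyl}benzene-1,3-diol | Oc1cc(O)cc(/C=C/c2ccc3c(c2)O[C@H](c2ccc(O)c(O)c2)[C@H](c2cc(O)cc(O)c2)O3)c1 | target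

**Totals**
Total step count: 15.
Longest linear sequence: 9 steps (1, 2, 4, 5, 8, 9, 10, 14, 15).

**Steps most likely to fail**

**Step 8 (new method).**
- β-Hydride or β-aryloxide elimination may outrun ring closure.
- Inner-sphere C–O bond formation with retention may erode the cis selectivity.
- Facial selectivity on an acyclic alkene may be poor.
- Traces of acid or electrophilic palladium may trigger acetalisation of the enol ether by the neighbouring phenol.

The fallback uses known chemistry, sets out from 2 and 10 and returns at 11. Wittig methylenation of 2 (Ph3PCH3Br, KOt-Bu, THF) would give 1-ethenyl-3,5-bis(methoxymethoxy)benzene F1. Mizoroki–Heck coupling of it with 10 (Pd(OAc)2, P(o-tol)3, Et3N, DMF, 90 °C) would give (E)-3,4,3′,5′-tetrakis(methoxymethoxy)stilbene F2. Shi epoxidation follows, using the L-fructose-derived ketone (1,2:4,5-di-O-isopropylidene-β-L-erythro-2,3-hexodiulo-2,6-pyranose), KHSO5 and K2CO3 buffer at 0 °C. It would give (2S,3S)-2-[3,4-bis(methoxymethoxy)phenyl]-3-[3,5-bis(methoxymethoxy)phenyl]oxirane F3. The caesium phenoxide of purchased methyl 4-fluoro-3-hydroxybenzoate (COC(=O)c1ccc(F)c(O)c1; Cs2CO3, DMF, 70 °C) would open the epoxide with inversion at the carbon next to the para-oxygenated ring. This forms O4–C3 and gives methyl 3-{(1R,2S)-1-[3,4-bis(methoxymethoxy)phenyl]-2-[3,5-bis(methoxymethoxy)phenyl]-2-hydroxyethoxy}-4-fluorobenzoate F4. NaH in DMF would then close O1–C8a by intramolecular SNAr para to the ester, with retention at C2. One inversion on a trans-epoxide gives the erythro, hence cis, compound 11.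

**Step 4.**
- Z-to-E drift may set in on prolonged heating.
- The moderately nucleophilic phenoxide may add sluggishly.
- Adventitious hydroxide may cleave the ester.
- The base may cause allyl-to-propenyl migration.

The fallback sets out from 2 (with 5 as partner) and returns at 6. Stork–Zhao olefination of 2 ([Ph3PCH2I]I, NaN(SiMe3)2, THF–DMPU, −78 °C) would give 1-[(Z)-2-iodoethenyl]-3,5-bis(methoxymethoxy)benzene F5. Ullmann-type vinylation of 5 with it (CuI, N,N-dimethylglycine, Cs2CO3, dioxane, 60 °C) forms the O–C(sp2) bond with retention of the alkene geometry and gives 6.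

**Step 15.**
- Acid may ionise the C3–O4 bond at the para-oxygenated benzylic position, causing cis-to-trans epimerisation or methanolysis.
- Acetal cleavage may be incomplete within the short exposure.

The fallback sets out from 17 and returns at 18, replacing Brønsted-acid hydrolysis by a protecting-group transposition. Et3SiOTf and 2,2′-bipyridyl (MeCN–CH2Cl2, 0 °C) convert aromatic MOM ethers directly into silyl ethers in a buffered medium. This would give (2S,3R)-3-[3,4-bis(triethylsilyloxy)phenyl]-2-[3,5-bis(triethylsilyloxy)phenyl]-6-{(E)-2-[3,5-bis(triethylsilyloxy)phenyl]ethenyl}-2,3-dihydro-1,4-benzodioxine F6. After purification it is desilylated with Et3N·3HF in THF at 0 °C, a weakly acidic fluoride source that generates no free phenoxide, to give 18.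

**Further compounds**
F1 | step 8 | 1-ethenyl-3,5-bis(methoxymethoxy)benzene | C=Cc1cc(OCOC)cc(OCOC)c1
F2 | step 8 | (E)-3,4,3′,5′-tetrakis(methoxymethoxy)stilbene | COCOc1ccc(/C=C/c2cc(OCOC)cc(OCOC)c2)cc1OCOC
F3 | step 8 | (2S,3S)-2-[3,4-bis(methoxymethoxy)phenyl]-3-[3,5-bis(methoxymethoxy)phenyl]oxirane | COCOc1ccc(cc1OCOC)[C@@H]1O[C@H]1c1cc(OCOC)cc(OCOC)c1
F4 | step 8 | methyl 3-{(1R,2S)-1-[3,4-bis(methoxymethoxy)phenyl]-2-[3,5-bis(methoxymethoxy)phenyl]-2-hydroxyethoxy}-4-fluorobenzoate | COC(=O)c1ccc(F)c(c1)O[C@H](c1ccc(OCOC)c(OCOC)c1)[C@H](c1cc(OCOC)cc(OCOC)c1)O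
F5 | step 4 | 1-[(Z)-2-iodoethenyl]-3,5-bis(methoxymethoxy)benzene | I/C=C\c1cc(OCOC)cc(OCOC)c1
F6 | step 15 | (2S,3R)-3-[3,4-bis(triethylsilyloxy)phenyl]-2-[3,5-bis(triethylsilyloxy)phenyl]-6-{(E)-2-[3,5-bis(triethylsilyloxy)phenyl]ethenyl}-2,3-dihydro-1,4-benzodioxine | CC[Si](CC)(CC)Oc1cc(O[Si](CC)(CC)CC)cc(/C=C/c2ccc3c(c2)O[C@H](c2ccc(O[Si](CC)(CC)CC)c(O[Si](CC)(CC)CC)c2)[C@H](c2cc(O[Si](CC)(CC)CC)cc(O[Si](CC)(CC)CC)c2)O3)c1
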